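## The problem

The target is an oxidised bisabolane whose cyclohexane ring (C1 methyl-bearing epoxide carbon, C2, C3 methylene, C4, C5, C6) is joined to the chain (C7 with its exocyclic methylene C14, C8, C9, C10, C11) through the single bond C4–C7; β denotes the ring face that carries C7, α the opposite face. The chain therefore has to be grown from a one-carbon handle on C4, and C7 must end as a 1,1-disubstituted alkene next to the C8 carbinol. Five of the seven stereocentres sit on the ring (β-epoxide at C1/C2, β side chain at C4, α oxygen at C5, β oxygen at C6) and can relay to one another: C4 fixes C5, C5 and C6 are vicinal, and the C6 oxygen decides the epoxide face. C8 (S) and C10 (R) are insulated from the ring and need reagent control. The three angelates isomerise to tiglates under nucleophilic, strongly basic or forcing acylation conditions, so they must arrive late and under stereoconservative conditions. Both epoxides are trisubstituted and acid-labile, a free C8 hydroxyl would open the C10–C11 epoxide to a tetrahydrofuran, and a carbonyl at C7 with an oxygen at C5 is set up for β-elimination. The enabling feature is that the C1–C2 epoxide is a masked C1=C2 alkene with the C6 oxygen allylic to it, so that C6–C1(Me)=C2–C3 is a 1-oxy-2-methylbutadiene and C4–C5 a dienophile carrying a carbon substituent (C7) and a latent oxygen.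

## Retrosynthesis

**Side-chain epoxide last (28 to 27).** The two C–O bonds of the C10–C11 epoxide are cut first. This epoxide is the most acid-sensitive group and would be attacked by a free C8 hydroxyl, so it should appear only after O8 is acylated. Triene triester 27 has one electron-rich trisubstituted alkene beside a hindered 1,1-disubstituted alkene and three electron-poor angelate alkenes. The forward reaction must be chemoselective and must set C10 by reagent control.

**Three angelates, one per step (27 to 26 to 25 to 24 to 21; acyl donor 23 from 22).** The three ester C–O bonds are cut in turn.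
- O8 is the only free hydroxyl of alcohol 21 and is acylated first, giving 24.
- Removal of the disiloxanediyl group gives diol 25, in which O5 is acylated (26) before the neopentyl-type O6 (27).
- Each acyl group comes from one charge of mixed anhydride 23, prepared once from angelic acid 22.

Against one exhaustive acylation of a triol, this order costs operations. In return the product esters never stand with a large excess of activated acid, and the middle step need not be site-selective, because any 6-monoester or diester formed there is carried to 27 by the next step. All three acylations lie after the organometallic and strongly basic steps.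

**C7–C8 bond with C8 set by the reagent (21 to 15 + 17).** Cutting C7–C8 gives alkenyl boronate 15 and homoprenyl carbamate 17. Acylation of lithiated 17 by the C7 ester would form the same bond. It would, however, leave a diisopropylcarbamate whose reductive removal the ring epoxide would not survive, and it would require a ketone methylenation beside two epimerisable centres. Lithiation–borylation (via 18, 19 and 20) expels the carbamate in the bond-forming step, delivers C7=C14 ready-made, and fixes C8 through the sparteine-controlled deprotonation. Carbamate 17 is one step from alcohol 16.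

**C7 handle adjusted (15 to 14 to 13 to 11).** Boronate 15 is traced through enol triflate 14 and methyl ketone 13 to ester 11 (via amide 12). C14 enters as a methyl nucleophile, and kinetic enolisation on the methyl side fixes the alkene position. The forward steps must leave the epoxide and the C4 configuration alone; both ring hydroxyls are masked as one disiloxanediyl group for this reason.

**C6 inverted and protecting groups exchanged (11 to 10 to 9 to 8 to 7 to 6).** The cycloaddition places O6 cis to the C5 substituent, whereas the target has it trans. Oxidation to epoxy ketone 8 and hydride reduction invert C6. The acetate of 9 is then exchanged for the silylene of 11, because an ester at O5 would not survive the organometallic steps. The reduction must deliver hydride from the α-face.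

**Epoxide and C5–O from alkene and acetyl (6 to 4).** Both oxygens come from one peracid treatment of cycloadduct 4 (via 5). The bulky C6 silyl ether sends the epoxide to the β-face, and the acetyl group becomes the acetate with retention. An acetyl group thus serves as a stand-in for the C5 oxygen and keeps the dienophile simple.

**Ring construction (4 to 2 + 3; 2 to 1).** Cutting C3–C4 and C5–C6 gives silyloxydiene 2 and oxo-enoate 3. One step builds the ring, sets C4, C5 and C6, and installs the C7 carbon and both future ring oxygens at C5 and C6. It must be regioselective (C6 to C5), endo-selective and enantioselective. Diene 2 is one step from enal 1.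

## Roads not taken

**Alternative 1:** The ring is cut at C4–C5 and C1=C2. Diphenylprolinol trimethylsilyl ether would catalyse the Michael addition of tert-butyl 3-oxopentanoate A3 to ethyl (E)-4-oxobut-2-enoate A2, and acid would then drive aldol condensation and loss of the tert-butyl ester to give enone A1.
- Merits: cheap, metal-free, two bonds in one pot, and C4 set by a well-understood iminium mechanism.
- Weak points: A1 has one stereocentre and no oxygen at C5. The C5 oxygen would need kinetic α'-enolate oxidation beside the acidic ester-bearing C4, with trans selectivity that has to be earned.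
- Comparison: for C6 and the ring epoxide this road is the better one. Luche reduction of the enone and hydroxyl-directed epoxidation would set both with no inversion, whereas the chosen plan spends three steps correcting C6. Against this, the chosen plan sets C4, C5 and C6 and places both ring oxygens in one cycloaddition, and it makes the C5–O bond with retention instead of by enolate chemistry.

**Alternative 2:** The ring is cut at C6–C1. CrCl2 with catalytic NiCl2 would convert the alkenyl iodide of acyclic aldehyde A5 into an alkenylchromium species that adds to the C6 aldehyde and gives cyclohexenol A4.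
- Merits: the whole side chain, including C8, is in place before the ring closes; the coupling tolerates most functional groups; the free C6 hydroxyl of A4 could direct the epoxidation.
- Weak points: A5 needs C4, C5 and C8 set in an open chain together with a (Z)-trisubstituted iodoalkene, which makes a long linear sequence. The ring closure forms one bond and one stereocentre, and its sense at C6 is not assured. Chromium is used in excess.
- Comparison: this road is as good or better in convergence and avoids all C7 chemistry on the ring. The chosen plan answers with a far shorter path to a ring in which three stereocentres relay from one catalytic step.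

**Alternative 3:** The ring is cut at C6–C1 and C2–C3. Ni(cod)2 (zerovalent nickel) with a chiral phosphine would couple methyl 3-oxocyclobutane-1-carboxylate A7 with 1-(trimethylsilyl)propyne A8 through oxidative cyclisation, β-carbon elimination and reductive elimination, giving silyl enone A6.
- Merits: atom-economical, and C4 arises by desymmetrisation of an achiral ketone.
- Weak points: an intermolecular enantioselective version with an unsymmetrical alkyne needs regio- and enantiocontrol at once, which is less secure. The silyl group must then be removed, and A6 has the same lack of a C5 oxygen as A1.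
- Comparison: equal in brevity up to a ring with C4 set, but all three ring oxygens remain to be installed; the chosen plan installs two of them during and directly after the key step.

Key step: step 2

Assumption: the enantiomer of the catalyst that gives the adduct as drawn is used in step 2.

## Route

Step 1
Reactants: 1 (E)-2-methylbut-2-enal
Product: 2 (E)-2-methyl-1-(triisopropylsilyloxy)buta-1,3-diene
Conditions: iPr3SiOTf, Et3N, Et2O, 0 °C → 25 °C
Reagents that add atoms: triisopropylsilyl trifluoromethanesulfonate, CC(C)[Si](OS(=O)(=O)C(F)(F)F)(C(C)C)C(C)C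
Why: O-silylation of the enal gives an oxocarbenium ion from which Et3N removes a γ-proton (silyl dienol ether formation); the s-trans enal gives the 1E geometry, which places the silyloxy group on the outside of the s-cis diene.

Step 2
Reactants: 2 (E)-2-methyl-1-(triisopropylsilyloxy)buta-1,3-diene; 3 methyl (E)-4-oxopent-2-enoate
Product: 4 methyl (1R,5S,6S)-6-acetyl-4-methyl-5-(triisopropylsilyloxy)cyclohex-3-ene-1-carboxylate (target locants: C4 ester β; C5 acetyl α; C6 silyl ether α)
Conditions: B-o-tolyl oxazaborolidine from α,α-diphenylprolinol (20 mol %; the enantiomer that delivers the (1R,5S,6S) adduct), Tf2NH (18 mol %), CH2Cl2, −78 → −40 °C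
Reagents that add atoms: none
Why: The protonated oxazaborolidine is a chiral boron Lewis acid that binds the more basic ketone oxygen of 3 anti to the methyl group, lowering the LUMO and placing its largest coefficient on the ester-bearing carbon (C4). The cycloaddition is a concerted, asynchronous, normal-demand Diels–Alder reaction in which the unsubstituted diene terminus (C3) bonds to C4 ahead of C6–C5; the closest known reaction type is the oxazaborolidinium-catalysed Diels–Alder reaction of enones and quinones with silyloxydienes. The cyclohexene ring closes by this intermolecular [4+2] mode, with both new bonds formed suprafacially on each partner. C4 and C5 come out trans because the E geometry of 3 is retained. C6 comes out cis to the acetyl group because the catalyst-bound acetyl sits endo and the silyloxy group of the 1E diene sits outside. The absolute configuration follows from the catalyst, whose aryl group covers one face of the bound C4=C5 bond so that the diene enters at the C4-re/C5-re face to give (4R,5S,6S) in target locants. The step needs regio-, endo- and enantioselectivity; ketone-over-ester binding secures the first and the chiral ion pair the other two. The bulky triisopropylsilyl group keeps silyl transfer and open-chain Michael addition from competing.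

Step 3
Reactants: 4 methyl (1R,5S,6S)-6-acetyl-4-methyl-5-(triisopropylsilyloxy)cyclohex-3-ene-1-carboxylate
Product: 6 methyl 5α-acetoxy-1β,2β-epoxy-1-methyl-6α-(triisopropylsilyloxy)cyclohexane-4β-carboxylate, via epoxy ketone 5 (not isolated)
Conditions: mCPBA (excess), NaHCO3, CH2Cl2, 0 → 35 °C
Reagents that add atoms: 3-chloroperoxybenzoic acid, OOC(=O)c1cccc(Cl)c1
Why: Prilezhaev epoxidation occurs first, on the β-face, because the pseudoaxial C6 silyl ether blocks the α-face and cannot hydrogen-bond to the peracid; the excess peracid then effects Baeyer–Villiger oxidation of the methyl ketone, in which the secondary C5 migrates in preference to methyl with retention, giving the 5α-acetate.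

Step 4
Reactants: 6 methyl 5α-acetoxy-1β,2β-epoxy-1-methyl-6α-(triisopropylsilyloxy)cyclohexane-4β-carboxylate
Product: 7 methyl 5α-acetoxy-1β,2β-epoxy-6α-hydroxy-1-methylcyclohexane-4β-carboxylate
Conditions: Bu4NF, AcOH, THF, 0 → 25 °C
Reagents that add atoms: none
Why: Fluoride-mediated desilylation; the acetic acid buffer keeps the medium non-basic, so neither acetyl shift from O5 to the cis O6 nor Payne rearrangement of the trans-epoxy alcohol should occur.

Step 5
Reactants: 7 methyl 5α-acetoxy-1β,2β-epoxy-6α-hydroxy-1-methylcyclohexane-4β-carboxylate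
Product: 8 methyl 5α-acetoxy-1β,2β-epoxy-1-methyl-6-oxocyclohexane-4β-carboxylate
Conditions: Dess–Martin periodinane, pyridine, CH2Cl2, 0 → 25 °C
Reagents that add atoms: none
Why: Dess–Martin oxidation under buffered, non-enolising conditions, so C5 and C4 keep their configuration and the epoxide is untouched.

Step 6
Reactants: 8 methyl 5α-acetoxy-1β,2β-epoxy-1-methyl-6-oxocyclohexane-4β-carboxylate
Product: 9 methyl 5α-acetoxy-1β,2β-epoxy-6β-hydroxy-1-methylcyclohexane-4β-carboxylate
Conditions: NaBH4, CeCl3·7H2O, MeOH, −78 °C
Reagents that add atoms: none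
Why: Luche reduction; in the half-chair with the C4 and C5 substituents equatorial, axial hydride delivery to C6 comes from the α-face, which is also the face anti to the epoxide C–O bond, so the new hydroxyl should be β (cis to the epoxide, trans to the acetate), and CeCl3 suppresses epoxide opening and ester reduction.

Step 7
Reactants: 9 methyl 5α-acetoxy-1β,2β-epoxy-6β-hydroxy-1-methylcyclohexane-4β-carboxylate
Product: 10 methyl 1β,2β-epoxy-5α,6β-dihydroxy-1-methylcyclohexane-4β-carboxylate
Conditions: K2CO3 (cat.), MeOH, 0 °C
Reagents that add atoms: none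
Why: Base-catalysed methanolysis removes the acetate while the methyl ester is degenerate in methanol; the cis-epoxy alcohol cannot undergo Payne rearrangement, and the gauche H4/O5 arrangement disfavours elimination.

Step 8
Reactants: 10 methyl 1β,2β-epoxy-5α,6β-dihydroxy-1-methylcyclohexane-4β-carboxylate
Product: 11 methyl 1β,2β-epoxy-1-methyl-5α,6β-O-(1,1,3,3-tetraisopropyldisiloxane-1,3-diyl)cyclohexane-4β-carboxylate
Conditions: (iPr2SiCl)2O, imidazole, DMF, 0 → 25 °C
Reagents that add atoms: 1,3-dichloro-1,1,3,3-tetraisopropyldisiloxane, CC(C)[Si](Cl)(C(C)C)O[Si](Cl)(C(C)C)C(C)C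
Why: The bifunctional chlorosilane silylates the less hindered O5 first and closes intramolecularly onto O6, a standard protection of trans-diequatorial 1,2-diols that masks both hydroxyls with one base-stable, fluoride-labile group.

Step 9
Reactants: 11 methyl 1β,2β-epoxy-1-methyl-5α,6β-O-(1,1,3,3-tetraisopropyldisiloxane-1,3-diyl)cyclohexane-4β-carboxylate
Product: 13 4β-acetyl-1β,2β-epoxy-1-methyl-5α,6β-O-(1,1,3,3-tetraisopropyldisiloxane-1,3-diyl)cyclohexane (C7 methyl ketone), via N-methoxy-N-methylamide 12 (not isolated)
Conditions: MeNH(OMe)·HCl, i-PrMgCl, THF, −20 °C; then MeMgCl, −20 → 0 °C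
Reagents that add atoms: methylmagnesium chloride, C[Mg]Cl
Why: Magnesium-amide aminolysis of the ester gives the N-methoxy-N-methylamide, and Grignard addition to it stops at the chelated tetrahedral intermediate, so the ketone appears only on work-up; the low temperature spares the epoxide and the C4 configuration.

Step 10
Reactants: 13 4β-acetyl-1β,2β-epoxy-1-methyl-5α,6β-O-(1,1,3,3-tetraisopropyldisiloxane-1,3-diyl)cyclohexane
Product: 14 1-(ring C4-yl)ethenyl trifluoromethanesulfonate (C7 enol triflate of 13; C7=C14H2)
Conditions: KN(SiMe3)2, PhNTf2, THF, −78 °C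
Reagents that add atoms: N-phenylbis(trifluoromethanesulfonimide), O=S(=O)(N(c1ccccc1)S(=O)(=O)C(F)(F)F)C(F)(F)F
Why: Kinetic deprotonation takes place on the methyl side and not at the hindered C4 methine, and O-triflation of the potassium enolate fixes C7=C14 as a 1,1-disubstituted enol triflate.

Step 11
Reactants: 14 1-(ring C4-yl)ethenyl trifluoromethanesulfonate
Product: 15 2-[1-(ring C4-yl)ethenyl]-4,4,5,5-tetramethyl-1,3,2-dioxaborolane (C7 alkenyl pinacol boronate)
Conditions: B2pin2, PdCl2(PPh3)2 (3 mol %), PPh3, KOPh, toluene, 50 °C
Reagents that add atoms: bis(pinacolato)diboron, CC1(C)OB(OC1(C)C)B1OC(C)(C)C(C)(C)O1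
Why: Miyaura borylation: oxidative addition of the enol triflate to zerovalent palladium, phenoxide-assisted transmetalation with the diboron reagent and reductive elimination; epoxide and silyl ethers are inert under these mild, weakly basic conditions.

Step 12
Reactants: 16 4-methylpent-3-en-1-ol
Product: 17 4-methylpent-3-en-1-yl N,N-diisopropylcarbamate
Conditions: iPr2NCOCl, Et3N, DMAP (cat.), CH2Cl2, 40 °C
Reagents that add atoms: N,N-diisopropylcarbamoyl chloride, CC(C)N(C(C)C)C(Cl)=O
Why: Carbamoylation of the primary alcohol; the carbamate directs and stabilises the later α-lithiation.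

Step 13
Reactants: 17 4-methylpent-3-en-1-yl N,N-diisopropylcarbamate; 15 C7 alkenyl pinacol boronate
Product: 21 (8S)-allylic alcohol bearing C7=C14H2 and C10=C11 with the 1β,2β-epoxide and the 5α,6β-disiloxanediyl group, via lithiated carbamate 18 (not isolated), via boronate complex 19 (not isolated), via allylic boronic ester 20 (not isolated)
Conditions: s-BuLi, (+)-sparteine, Et2O, −78 °C; then 15, −78 → 35 °C; then H2O2, NaOH, THF–H2O, 0 °C
Reagents that add atoms: hydrogen peroxide, OO
Why: Sparteine-mediated enantioselective α-deprotonation gives the configurationally stable (R)-organolithium; borylation with retention, 1,2-migration of the alkenyl group with inversion and loss of the carbamate (lithiation–borylation), then C–B oxidation with retention give the (8S)-alcohol, so C8 is under reagent control.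

Step 14
Reactants: 22 angelic acid ((Z)-2-methylbut-2-enoic acid)
Product: 23 angelic 2,4,6-trichlorobenzoic anhydride ((Z)-2-methylbut-2-enoic 2,4,6-trichlorobenzoic anhydride)
Conditions: 2,4,6-Cl3C6H2COCl, Et3N, toluene, 0 → 25 °C; filtration, used as a toluene solution
Reagents that add atoms: 2,4,6-trichlorobenzoyl chloride, O=C(Cl)c1c(Cl)cc(Cl)cc1Cl
Why: Mixed-anhydride formation (the activation half of the Yamaguchi esterification): the triethylammonium carboxylate attacks the aroyl chloride; the ammonium chloride is filtered off so that the acyl donor carries no amine into the acylations, and one batch serves steps 15, 17 and 18.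

Step 15
Reactants: 21 (8S)-allylic alcohol with the 5α,6β-disiloxanediyl group; 23 angelic 2,4,6-trichlorobenzoic anhydride
Product: 24 (8S)-8-O-angeloyl derivative of 21 (1β,2β-epoxide; 5α,6β-disiloxanediyl group; C7=C14H2; C10=C11)
Conditions: 23 (slight excess), NaHCO3 (solid), toluene, 80 °C
Reagents that add atoms: none
Why: Thermal acyl transfer from the mixed anhydride (Yamaguchi-type esterification without a nucleophilic catalyst): the alcohol attacks the unhindered angeloyl carbonyl and not the 2,6-dichloro-flanked aroyl carbonyl, and the absence of amine or pyridine catalysts is what keeps the Z-alkene from isomerising; O8 is the only free hydroxyl, so the site is unambiguous, and solid NaHCO3 takes up the liberated acid to protect the epoxide.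

Step 16
Reactants: 24 (8S)-8-O-angeloyl derivative of 21
Product: 25 (8S)-8-O-angeloyl-1β,2β-epoxy-5α,6β-diol (C7=C14H2; C10=C11)
Conditions: Bu4NF, AcOH, THF, 0 → 25 °C
Reagents that add atoms: none
Why: Fluoride cleaves both Si–O bonds of the disiloxanediyl group; under acetic acid buffering the angelate, the cis-epoxy alcohol and the allylic ester should be unaffected, and the remote O8 ester has no low-energy path for migration to the ring hydroxyls.

Step 17
Reactants: 25 (8S)-8-O-angeloyl-1β,2β-epoxy-5α,6β-diol; 23 angelic 2,4,6-trichlorobenzoic anhydride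
Product: 26 (8S)-5α,8-di-O-angeloyl-1β,2β-epoxy-6β-ol (C7=C14H2; C10=C11)
Conditions: 23 (1 equiv, slow addition), NaHCO3 (solid), toluene, 50 → 60 °C
Reagents that add atoms: none
Why: The same catalyst-free mixed-anhydride acylation with one equivalent of donor; O5 should react first because O6 is neopentyl-like (flanked by the fully substituted C1) and hydrogen-bonded to the cis epoxide oxygen, and any 6-monoester or diester formed by leakage is carried to the same triester in step 18, so high site selectivity is not required.

Step 18
Reactants: 26 (8S)-5α,8-di-O-angeloyl-1β,2β-epoxy-6β-ol; 23 angelic 2,4,6-trichlorobenzoic anhydride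
Product: 27 5α,6β,8-tri-O-angeloyl triene (1β,2β-epoxide; C7=C14H2; C10=C11)
Conditions: 23 (excess), NaHCO3 (solid), toluene, 80 °C
Reagents that add atoms: none
Why: Mixed-anhydride acylation of the remaining hindered O6 at higher temperature and donor concentration, again without a nucleophilic catalyst so that neither the incoming nor the two resident angelates isomerise to tiglates.

Step 19
Reactants: 27 5α,6β,8-tri-O-angeloyl triene
Product: 28 CNP0258231.3 (target; 10R epoxide)
Conditions: D-fructose-derived Shi ketone (30 mol %), Oxone (2KHSO5·KHSO4·K2SO4), K2CO3, Bu4NHSO4, MeCN–CH2(OMe)2, aq. Na2B4O7 buffer (pH 10.5), 0 °C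
Reagents that add atoms: potassium peroxymonosulfate, [K+].[O-]S(=O)(=O)OO
Why: Shi epoxidation: the chiral dioxirane reacts fastest with the electron-rich trisubstituted C10=C11 and should leave the hindered C7=C14 and the electron-poor angelate alkenes; the spiro transition state of the D-fructose-derived ketone gives the 10R epoxide, and the cold pH 10.5 medium spares the esters and the ring epoxide.

## Compound list

1 | (E)-2-methylbut-2-enal | C/C=C(\C)C=O | starting material
2 | (E)-2-methyl-1-(triisopropylsilyloxy)buta-1,3-diene | C=C/C(C)=C/O[Si](C(C)C)(C(C)C)C(C)C | intermediate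
3 | methyl (E)-4-oxopent-2-enoate | COC(=O)/C=C/C(C)=O | starting material
4 | methyl (1R,5S,6S)-6-acetyl-4-methyl-5-(triisopropylsilyloxy)cyclohex-3-ene-1-carboxylate | COC(=O)[C@@H]1CC=C(C)[C@@H](O[Si](C(C)C)(C(C)C)C(C)C)[C@H]1C(C)=O | intermediate
5 | methyl 5α-acetyl-1β,2β-epoxy-1-methyl-6α-(triisopropylsilyloxy)cyclohexane-4β-carboxylate | COC(=O)[C@@H]1C[C@@H]2O[C@]2(C)[C@@H](O[Si](C(C)C)(C(C)C)C(C)C)[C@H]1C(C)=O | intermediate (not isolated)
6 | methyl 5α-acetoxy-1β,2β-epoxy-1-methyl-6α-(triisopropylsilyloxy)cyclohexane-4β-carboxylate | COC(=O)[C@@H]1C[C@@H]2O[C@]2(C)[C@@H](O[Si](C(C)C)(C(C)C)C(C)C)[C@H]1OC(C)=O | intermediate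
7 | methyl 5α-acetoxy-1β,2β-epoxy-6α-hydroxy-1-methylcyclohexane-4β-carboxylate | COC(=O)[C@@H]1C[C@@H]2O[C@]2(C)[C@@H](O)[C@H]1OC(C)=O | intermediate
8 | methyl 5α-acetoxy-1β,2β-epoxy-1-methyl-6-oxocyclohexane-4β-carboxylate | COC(=O)[C@@H]1C[C@@H]2O[C@]2(C)C(=O)[C@H]1OC(C)=O | intermediate
9 | methyl 5α-acetoxy-1β,2β-epoxy-6β-hydroxy-1-methylcyclohexane-4β-carboxylate | COC(=O)[C@@H]1C[C@@H]2O[C@]2(C)[C@H](O)[C@H]1OC(C)=O | intermediate
10 | methyl 1β,2β-epoxy-5α,6β-dihydroxy-1-methylcyclohexane-4β-carboxylate | COC(=O)[C@@H]1C[C@@H]2O[C@]2(C)[C@H](O)[C@H]1O | intermediate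
11 | methyl 1β,2β-epoxy-1-methyl-5α,6β-O-(1,1,3,3-tetraisopropyldisiloxane-1,3-diyl)cyclohexane-4β-carboxylate | COC(=O)[C@@H]1C[C@@H]2O[C@]2(C)[C@H](O[Si](C(C)C)(C(C)C)O[Si](C(C)C)(C(C)C)O3)[C@H]13 | intermediate
12 | N-methoxy-N-methylamide corresponding to ester 11 | CON(C)C(=O)[C@@H]1C[C@@H]2O[C@]2(C)[C@H](O[Si](C(C)C)(C(C)C)O[Si](C(C)C)(C(C)C)O3)[C@H]13 | intermediate (not isolated)
13 | 4β-acetyl-1β,2β-epoxy-1-methyl-5α,6β-O-(1,1,3,3-tetraisopropyldisiloxane-1,3-diyl)cyclohexane | CC(=O)[C@@H]1C[C@@H]2O[C@]2(C)[C@H](O[Si](C(C)C)(C(C)C)O[Si](C(C)C)(C(C)C)O3)[C@H]13 | intermediate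
14 | C7 enol triflate of 13 (C7=C14H2) | C=C(OS(=O)(=O)C(F)(F)F)[C@@H]1C[C@@H]2O[C@]2(C)[C@H](O[Si](C(C)C)(C(C)C)O[Si](C(C)C)(C(C)C)O3)[C@H]13 | intermediate
15 | C7 alkenyl pinacol boronate | C=C(B1OC(C)(C)C(C)(C)O1)[C@@H]1C[C@@H]2O[C@]2(C)[C@H](O[Si](C(C)C)(C(C)C)O[Si](C(C)C)(C(C)C)O3)[C@H]13 | intermediate
16 | 4-methylpent-3-en-1-ol | CC(C)=CCCO | starting material
17 | 4-methylpent-3-en-1-yl N,N-diisopropylcarbamate | CC(C)=CCCOC(=O)N(C(C)C)C(C)C | intermediate
18 | (R)-1-lithio-4-methylpent-3-en-1-yl N,N-diisopropylcarbamate (sparteine complex; ligand not drawn) | CC(C)=CC[C@@H]([Li])OC(=O)N(C(C)C)C(C)C | intermediate (not isolated)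
19 | lithium alkenyl(α-carbamoyloxyalkyl) pinacol boronate complex from 18 and 15 | [Li+].CC(C)=CC[C@H](OC(=O)N(C(C)C)C(C)C)[B-]1(OC(C)(C)C(C)(C)O1)C(=C)[C@@H]1C[C@@H]2O[C@]2(C)[C@H](O[Si](C(C)C)(C(C)C)O[Si](C(C)C)(C(C)C)O3)[C@H]13 | intermediate (not isolated)
20 | C8 allylic pinacol boronic ester (boron where O8 of 21 will stand) | CC(C)=CC[C@H](B1OC(C)(C)C(C)(C)O1)C(=C)[C@@H]1C[C@@H]2O[C@]2(C)[C@H](O[Si](C(C)C)(C(C)C)O[Si](C(C)C)(C(C)C)O3)[C@H]13 | intermediate (not isolated)
21 | (8S)-allylic alcohol with 1β,2β-epoxide and 5α,6β-disiloxanediyl group | CC(C)=CC[C@H](O)C(=C)[C@@H]1C[C@@H]2O[C@]2(C)[C@H](O[Si](C(C)C)(C(C)C)O[Si](C(C)C)(C(C)C)O3)[C@H]13 | intermediate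
22 | angelic acid ((Z)-2-methylbut-2-enoic acid) | C/C=C(/C)C(=O)O | starting material
23 | angelic 2,4,6-trichlorobenzoic anhydride | C/C=C(/C)C(=O)OC(=O)c1c(Cl)cc(Cl)cc1Cl | intermediate
24 | (8S)-8-O-angeloyl derivative of 21 (5α,6β-disiloxanediyl group retained) | C=C([C@H](CC=C(C)C)OC(=O)/C(C)=C\C)[C@@H]1C[C@@H]2O[C@]2(C)[C@H](O[Si](C(C)C)(C(C)C)O[Si](C(C)C)(C(C)C)O3)[C@H]13 | intermediate
25 | (8S)-8-O-angeloyl-1β,2β-epoxy-5α,6β-diol | C=C([C@H](CC=C(C)C)OC(=O)/C(C)=C\C)[C@@H]1C[C@@H]2O[C@]2(C)[C@H](O)[C@H]1O | intermediate
26 | (8S)-5α,8-di-O-angeloyl-1β,2β-epoxy-6β-ol | C=C([C@H](CC=C(C)C)OC(=O)/C(C)=C\C)[C@@H]1C[C@@H]2O[C@]2(C)[C@H](O)[C@H]1OC(=O)/C(C)=C\C | intermediate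
27 | 5α,6β,8-tri-O-angeloyl triene (10,11-alkene) | C=C([C@H](CC=C(C)C)OC(=O)/C(C)=C\C)[C@@H]1C[C@@H]2O[C@]2(C)[C@H](OC(=O)/C(C)=C\C)[C@H]1OC(=O)/C(C)=C\C | intermediate
28 | CNP0258231.3 | C=C([C@H](C[C@H]1OC1(C)C)OC(=O)/C(C)=C\C)[C@@H]1C[C@@H]2O[C@]2(C)[C@H](OC(=O)/C(C)=C\C)[C@H]1OC(=O)/C(C)=C\C | target

## Step count and least certain steps

Total: 19 steps. Longest linear sequence: 17 steps (steps 1–11, 13 and 15–19); steps 12 and 14 are one-step side branches.

**Step 2 (key step).** The silyloxydiene may react by silyl transfer or open-chain Michael addition instead of cycloaddition, part of the catalyst may bind the ester and erode regiocontrol, and facial discrimination on this doubly activated dienophile may be incomplete. Fallback: 2 and 3 are combined with the achiral Lewis acid Me2AlCl in CH2Cl2 at −78 °C, which still binds the ketone and should give the racemic adduct F1. Preparative chromatography of F1 on a chiral stationary phase then supplies 4, where the route is rejoined.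

**Step 3.** Migration of the hindered, inductively deactivated C5 may be slow, so that acid-promoted opening of the new epoxide competes during the long exposure. Fallback: the order is reversed. Compound 4 is oxidised with Me3SiOOSiMe3 and catalytic Me3SiOTf in CH2Cl2 at −40 °C, a Baeyer–Villiger variant that leaves alkenes alone, to give the cyclohexenyl acetate F2. Short treatment of F2 with mCPBA then gives 6.

**Step 6.** Hydride may approach from the β-face and return the 6α-alcohol through poor facial selectivity. Fallback: steps 5–7 are replaced by a Mitsunobu inversion. Compound 7 is treated with 4-nitrobenzoic acid, PPh3 and diisopropyl azodicarboxylate to give the inverted 6β-(4-nitrobenzoate) F3, and methanolysis of both esters of F3 with K2CO3 in MeOH gives 10.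

**Step 13.** Formation of the boronate complex from the α-branched alkenyl boronate may be slow or reversible, migration may be incomplete, and the lithiated carbamate may lose configurational integrity on warming. Fallback, setting out from 14 and returning at 21: Dess–Martin oxidation of 16 gives 4-methylpent-3-enal F4. Nozaki–Hiyama–Kishi coupling of 14 with F4 (CrCl2, catalytic NiCl2, DMF) gives the C8-epimeric allylic alcohols F5. Dess–Martin oxidation of F5 gives the enone F6. Corey–Bakshi–Shibata reduction of F6 with the (R)-methyl oxazaborolidine and catecholborane sets 8S and gives 21.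

**Step 18.** Acylation of the neopentyl-type O6 may stall, and forcing it may bring Z to E isomerisation of the incoming or the resident angelates. Fallback, setting out from 26 and returning at 27: 26 is esterified at O6 with 2-[bis(2,2,2-trifluoroethoxy)phosphoryl]propanoic acid (N,N'-diisopropylcarbodiimide, DMAP, CH2Cl2) to the 6-O-phosphonopropionate F7. Still–Gennari olefination of F7 with acetaldehyde (KN(SiMe3)2, 18-crown-6, THF, −78 °C) builds the third Z-alkene on the ester already in place and gives 27.

## Further compounds

F1 | step 2 | racemic 4 (1:1 mixture of 4 and its enantiomer) | COC(=O)[C@@H]1CC=C(C)[C@@H](O[Si](C(C)C)(C(C)C)C(C)C)[C@H]1C(C)=O.COC(=O)[C@H]1CC=C(C)[C@H](O[Si](C(C)C)(C(C)C)C(C)C)[C@@H]1C(C)=O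
F2 | step 3 | methyl 5α-acetoxy-1-methyl-6α-(triisopropylsilyloxy)cyclohex-1-ene-4β-carboxylate (target locants; acetate in place of the acetyl group of 4) | COC(=O)[C@@H]1CC=C(C)[C@@H](O[Si](C(C)C)(C(C)C)C(C)C)[C@H]1OC(C)=O
F3 | step 6 | methyl 5α-acetoxy-1β,2β-epoxy-1-methyl-6β-(4-nitrobenzoyloxy)cyclohexane-4β-carboxylate | COC(=O)[C@@H]1C[C@@H]2O[C@]2(C)[C@H](OC(=O)c3ccc(cc3)[N+](=O)[O-])[C@H]1OC(C)=O
F4 | step 13 | 4-methylpent-3-enal | CC(C)=CCC=O
F5 | step 13 | C8-epimeric mixture of allylic alcohol 21 | CC(C)=CCC(O)C(=C)[C@@H]1C[C@@H]2O[C@]2(C)[C@H](O[Si](C(C)C)(C(C)C)O[Si](C(C)C)(C(C)C)O3)[C@H]13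
F6 | step 13 | C8 enone (2-methylene ketone) | CC(C)=CCC(=O)C(=C)[C@@H]1C[C@@H]2O[C@]2(C)[C@H](O[Si](C(C)C)(C(C)C)O[Si](C(C)C)(C(C)C)O3)[C@H]13
F7 | step 18 | 6β-O-{2-[bis(2,2,2-trifluoroethoxy)phosphoryl]propanoyl} derivative of 26 | C=C([C@H](CC=C(C)C)OC(=O)/C(C)=C\C)[C@@H]1C[C@@H]2O[C@]2(C)[C@H](OC(=O)C(C)P(=O)(OCC(F)(F)F)OCC(F)(F)F)[C@H]1OC(=O)/C(C)=C\C
A1 | alternative 1 | ethyl (1R)-4-methyl-5-oxocyclohex-3-ene-1-carboxylate | CCOC(=O)[C@@H]1CC=C(C)C(=O)C1
A2 | alternative 1 | ethyl (E)-4-oxobut-2-enoate | CCOC(=O)/C=C/C=O
A3 | alternative 1 | tert-butyl 3-oxopentanoate | CCC(=O)CC(=O)OC(C)(C)C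
A4 | alternative 2 | cyclohexenol with free 6β-hydroxyl, 5α-(4-methoxybenzyl) ether and 8-silyl ether | C=C([C@H](CC=C(C)C)O[Si](C)(C)C(C)(C)C)[C@@H]1CC=C(C)[C@H](O)[C@H]1OCc1ccc(OC)cc1
A5 | alternative 2 | acyclic (Z)-iodoalkenyl C6 aldehyde | C=C([C@H](CC=C(C)C)O[Si](C)(C)C(C)(C)C)[C@H](C/C=C(/C)I)[C@H](OCc1ccc(OC)cc1)C=O
A6 | alternative 3 | methyl (1S)-4-methyl-5-oxo-3-(trimethylsilyl)cyclohex-3-ene-1-carboxylate | COC(=O)[C@@H]1CC([Si](C)(C)C)=C(C)C(=O)C1
A7 | alternative 3 | methyl 3-oxocyclobutane-1-carboxylate | COC(=O)C1CC(=O)C1
A8 | alternative 3 | 1-(trimethylsilyl)propyne | CC#C[Si](C)(C)C
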